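**Plan**

- Retrosynthesis: the butenolide is traced back to a 3-furyl ring and the Z-allylic diol to an α,β-unsaturated δ-lactone. The chain is cut at C12–C13 (alkylborane + α-iodolactone) and at C9–C11 (enol triflate + vinyl). Ring B is cut at C7–C8 and C8–C9 by excising CH–CH3.
- Enabling feature: in ring B (C5–C10) the methyl-bearing C8 lies between the C7 methylene and C9, which sits on the quaternary C10. Without C8 and its methyl, ring B is the five-membered ketone ring of the Hajos–Parrish hydrindenedione.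
- Forward: ring A is present in 1 and ring B arises by one-carbon ring enlargement (step 1). gem-Dimethylation, deoxygenation and hydrogenation give the trans-decalone. Triflate, vinyl and hydroboration/Suzuki coupling join the lactone fragment, then the lactone is reduced and the furan oxidised.
- Stereochemistry: C10 comes from enantiopure (S)-1 (L-proline-derived). C5 is set by hydrogenation opposite the angular methyl, C16 by Brown allylation, and the C13=C14 geometry by the six-membered lactone ring.

Key step: step 1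

Remarks: Numbering is decalin C1–C10 as in labdanes; C11 and C12 are the CH2CH2 on C9; C13=C14 is the side-chain alkene with CH2OH on C13; C15 is the next CH2; C16 is the carbinol carbon. Compounds 1, 2 and 12 are assumed to be purchasable. C8 is drawn as its equatorial epimer in 4–9; a mixture there would not matter because C8 becomes sp2 in 10.

**Route**

Step 1
Reactants: 1 (S)-7a-methyl-2,3,7,7a-tetrahydro-1H-indene-1,5(6H)-dione ((S)-Hajos–Parrish ketone); 2 N-ethyl-N-nitrosourea
Product: 4 (2R,8aS)-2,8a-dimethyl-3,4,8,8a-tetrahydronaphthalene-1,6(2H,7H)-dione, via diazoethane 3 (not isolated)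
Conditions: 2, 40% aq KOH, Et2O, 0 °C, ethereal layer dried over KOH; added to 1, BF3·OEt2 (20 mol %), CH2Cl2, −78 → −20 °C; then DBU (cat.), CH2Cl2, rt
Reagents that add atoms: none
Why: BF3 activates the strained cyclopentanone carbonyl (C9), the nucleophilic carbon of diazoethane adds to it to give a β-oxido diazonium betaine, and the ring CH2 (C7) migrates antiperiplanar to the departing N2, so that C8–C9 and C7–C8 form in one operation. This is the Lewis-acid-promoted diazoalkane homologation of cyclic ketones (Büchner–Curtius–Schlotterbeck type), the reaction used for D-ring enlargement of 17-keto steroids. Ring B is not closed end to end but grows from five to six members by this 1,2-shift, so no Baldwin mode applies. The new C8 centre is formed as a mixture and should be equilibrated by DBU to the equatorial (2R) epimer with methyl trans to the angular methyl; it is planarised in step 7, so its configuration is immaterial. The step needs CH2 rather than quaternary-carbon migration (the betaine keeps the methyl-bearing diazonium carbon away from C10), attack at the cyclopentanone rather than the enone (ring strain against a weakly electrophilic vinylogous carbonyl), and a single insertion (the product ketone is flanked by a quaternary and a tertiary carbon).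

Step 2
Reactants: 4 (2R,8aS)-2,8a-dimethyl-3,4,8,8a-tetrahydronaphthalene-1,6(2H,7H)-dione
Product: 5 (4aS,5S,6R)-5-hydroxy-4a,6-dimethyl-4,4a,5,6,7,8-hexahydronaphthalen-2(3H)-one
Conditions: NaBH4 (0.3 equiv), EtOH, −20 °C; acetone, then H2O
Reagents that add atoms: none
Why: Chemoselective borohydride reduction, in which the saturated C9 ketone should react faster than the vinylogous β,β-disubstituted enone carbonyl at low temperature with a deficit of hydride (as in the parent Wieland–Miescher series); hydride enters from the α face opposite the angular methyl to give the equatorial 9β-alcohol, a centre that only protects C9 and is oxidised again in step 6.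

Step 3
Reactants: 5 (4aS,5S,6R)-5-hydroxy-4a,6-dimethyl-4,4a,5,6,7,8-hexahydronaphthalen-2(3H)-one
Product: 6 (4aS,5S,6R)-5-hydroxy-1,1,4a,6-tetramethyl-3,4,4a,5,6,7-hexahydronaphthalen-2(1H)-one
Conditions: t-BuOK (3 equiv), t-BuOH/THF, rt; MeI (excess), 0 °C → rt
Reagents that add atoms: iodomethane, CI
Why: Deconjugative gem-dialkylation of an enone, in which the extended dienolate is methylated twice at C4 with the double bond moving to C5=C6, while the hindered secondary alkoxide should not be O-methylated at a competitive rate and C8 can no longer enolise.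

Step 4
Reactants: 6 (4aS,5S,6R)-5-hydroxy-1,1,4a,6-tetramethyl-3,4,4a,5,6,7-hexahydronaphthalen-2(1H)-one
Product: 7 (1S,2R,8aS)-2,5,5,8a-tetramethyl-1,2,3,5,6,7,8,8a-octahydronaphthalen-1-ol
Conditions: N2H4·H2O, KOH, diethylene glycol, 130 → 210 °C
Reagents that add atoms: none
Why: Wolff–Kishner reduction (Huang-Minlon procedure) removes the C3 carbonyl through its hydrazone; the C5=C6 bond lies between two quaternary carbons and cannot migrate, and the free alcohol is inert to hot alkali.

Step 5
Reactants: 7 (1S,2R,8aS)-2,5,5,8a-tetramethyl-1,2,3,5,6,7,8,8a-octahydronaphthalen-1-ol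
Product: 8 (1S,2R,4aS,8aS)-2,5,5,8a-tetramethyldecahydronaphthalen-1-ol
Conditions: H2 (5 atm), 10% Pd/C, EtOH, rt
Reagents that add atoms: none
Why: Heterogeneous hydrogenation, in which the β face of C5=C6 is screened by the axial angular methyl and the 4β-methyl, so hydrogen should add from the α face and set C5 with H trans to the angular methyl (trans-decalin), as is usual for 4,4-dimethyl-Δ5 systems.

Step 6
Reactants: 8 (1S,2R,4aS,8aS)-2,5,5,8a-tetramethyldecahydronaphthalen-1-ol
Product: 9 (2R,4aS,8aS)-2,5,5,8a-tetramethyloctahydronaphthalen-1(2H)-one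
Conditions: TPAP (5 mol %), NMO, 4 Å MS, CH2Cl2, rt
Reagents that add atoms: none
Why: Ley–Griffith oxidation converts the hindered secondary alcohol into the ketone under neutral conditions, leaving C5 and C10 untouched.

Step 7
Reactants: 9 (2R,4aS,8aS)-2,5,5,8a-tetramethyloctahydronaphthalen-1(2H)-one
Product: 10 (4aS,8aS)-2,5,5,8a-tetramethyl-3,4,4a,5,6,7,8,8a-octahydronaphthalen-1-yl trifluoromethanesulfonate
Conditions: LDA, THF, −78 → 0 °C; PhNTf2, 0 °C → rt
Reagents that add atoms: N-phenylbis(trifluoromethanesulfonimide), O=S(=O)(N(c1ccccc1)S(=O)(=O)C(F)(F)F)C(F)(F)F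
Why: Enolate O-sulfonylation, in which 9 has a single α-hydrogen (C8–H), so only the C8=C9 enolate can form and is trapped as the tetrasubstituted enol triflate, as with 2,2,6-trimethylcyclohexanone.

Step 8
Reactants: 10 (4aS,8aS)-2,5,5,8a-tetramethyl-3,4,4a,5,6,7,8,8a-octahydronaphthalen-1-yl trifluoromethanesulfonate
Product: 11 (4aS,8aS)-1-ethenyl-2,5,5,8a-tetramethyl-3,4,4a,5,6,7,8,8a-octahydronaphthalene
Conditions: tributyl(vinyl)stannane, Pd2(dba)3 (cat.), AsPh3, LiCl, NMP, 60 °C
Reagents that add atoms: tributyl(vinyl)stannane, C=C[Sn](CCCC)(CCCC)CCCC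
Why: Stille coupling of an alkenyl triflate with a vinylstannane (LiCl and AsPh3 for a hindered triflate) forms C9–C11 without touching a stereocentre.

Step 9
Reactants: 12 furan-3-carbaldehyde
Product: 13 (R)-1-(furan-3-yl)but-3-en-1-ol
Conditions: (+)-Ipc2B(allyl), Et2O, −78 °C; then 3 M NaOH, 30% H2O2, rt
Reagents that add atoms: (+)-B-allyldiisopinocampheylborane, C=CCB([C@H]1C[C@H]2C[C@@H]([C@@H]1C)C2(C)C)[C@H]1C[C@H]2C[C@@H]([C@@H]1C)C2(C)C
Why: Brown allylation, in which the reagent derived from (−)-α-pinene delivers allyl to the Re face of the aldehyde through a chair six-membered transition state and so sets the (R)-carbinol C16, the furyl group taking the place that phenyl has with benzaldehyde.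

Step 10
Reactants: 13 (R)-1-(furan-3-yl)but-3-en-1-ol
Product: 14 (R)-1-(furan-3-yl)but-3-en-1-yl prop-2-enoate
Conditions: acryloyl chloride, Et3N, DMAP (cat.), CH2Cl2, 0 °C
Reagents that add atoms: acryloyl chloride, C=CC(=O)Cl
Why: DMAP-catalysed O-acylation of the secondary alcohol gives the metathesis substrate without affecting C16.

Step 11
Reactants: 14 (R)-1-(furan-3-yl)but-3-en-1-yl prop-2-enoate
Product: 15 (R)-6-(furan-3-yl)-5,6-dihydro-2H-pyran-2-one
Conditions: Grubbs II (5 mol %), CH2Cl2, 40 °C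
Reagents that add atoms: none
Why: Ring-closing metathesis of the acrylate with the terminal alkene closes the six-membered unsaturated lactone, whose ring holds the future CH2OH carbon and C15 cis across the future C13=C14 bond.

Step 12
Reactants: 15 (R)-6-(furan-3-yl)-5,6-dihydro-2H-pyran-2-one
Product: 16 (R)-6-(furan-3-yl)-3-iodo-5,6-dihydro-2H-pyran-2-one
Conditions: I2, pyridine/CH2Cl2 (1:1), 0 °C → rt, dark
Reagents that add atoms: iodine, II
Why: α-Iodination of an α,β-unsaturated carbonyl compound by the Baylis–Hillman-type sequence (pyridine adds at the β-carbon, the enolate is iodinated, pyridine is expelled); I2/pyridine should be too weak an electrophile to iodinate the 3-substituted furan, and C16 is not involved.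

Step 13
Reactants: 11 (4aS,8aS)-1-ethenyl-2,5,5,8a-tetramethyl-3,4,4a,5,6,7,8,8a-octahydronaphthalene; 16 (R)-6-(furan-3-yl)-3-iodo-5,6-dihydro-2H-pyran-2-one
Product: 18 (6R)-6-(furan-3-yl)-3-{2-[(4aS,8aS)-2,5,5,8a-tetramethyl-3,4,4a,5,6,7,8,8a-octahydronaphthalen-1-yl]ethyl}-5,6-dihydro-2H-pyran-2-one, via alkylborane 17 (not isolated)
Conditions: 11, 9-BBN, THF, 0 °C → rt; then 16, PdCl2(dppf) (5 mol %), AsPh3, Cs2CO3, DMF/H2O, rt
Reagents that add atoms: none
Why: Hydroboration followed by B-alkyl Suzuki–Miyaura coupling, in which 9-BBN should add only to the monosubstituted vinyl group (boron on terminal C12, the tetrasubstituted C8=C9 bond being inert) and the primary alkylborane couples with the α-iodoenoate to form C12–C13 with the ring-fixed alkene geometry retained.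

Step 14
Reactants: 18 (6R)-6-(furan-3-yl)-3-{2-[(4aS,8aS)-2,5,5,8a-tetramethyl-3,4,4a,5,6,7,8,8a-octahydronaphthalen-1-yl]ethyl}-5,6-dihydro-2H-pyran-2-one
Product: 19 (1R,3Z)-1-(furan-3-yl)-4-(hydroxymethyl)-6-[(4aS,8aS)-2,5,5,8a-tetramethyl-3,4,4a,5,6,7,8,8a-octahydronaphthalen-1-yl]hex-3-en-1-ol
Conditions: DIBAL-H (5 equiv), CH2Cl2, −78 → 0 °C; Rochelle salt
Reagents that add atoms: none
Why: DIBAL-H reduces the unsaturated lactone by 1,2-addition through the lactol to the primary allylic alcohol and frees the C16 hydroxyl; the cis relation of CH2OH and C15 imposed by the ring is kept, so the alkene is Z.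

Step 15
Reactants: 19 (1R,3Z)-1-(furan-3-yl)-4-(hydroxymethyl)-6-[(4aS,8aS)-2,5,5,8a-tetramethyl-3,4,4a,5,6,7,8,8a-octahydronaphthalen-1-yl]hex-3-en-1-ol
Product: 21 4-{(1R,3Z)-1-hydroxy-4-(hydroxymethyl)-6-[(4aS,8aS)-2,5,5,8a-tetramethyl-3,4,4a,5,6,7,8,8a-octahydronaphthalen-1-yl]hex-3-en-1-yl}furan-2(5H)-one, via hydroxybutenolide 20 (not isolated)
Conditions: O2, hν (visible), rose bengal (cat.), i-Pr2NEt, CH2Cl2, −78 °C; then NaBH4, EtOH, 0 °C; 1 M HCl
Reagents that add atoms: dioxygen, O=O
Why: Dye-sensitised photooxygenation of a 3-substituted furan with a hindered amine, in which singlet oxygen adds [4+2] across furan positions 2 and 5, the base removes the less hindered H-5 of the endoperoxide so that the carbonyl forms remote from the side chain, and NaBH4 reduction of the open aldehyde-acid form followed by acid lactonisation should give the β-substituted butenolide; at −78 °C the furan is expected to capture singlet oxygen faster than either alkene.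

**Compound list**

1 | (S)-7a-methyl-2,3,7,7a-tetrahydro-1H-indene-1,5(6H)-dione ((S)-Hajos–Parrish ketone) | C[C@]12CCC(=O)C=C1CCC2=O | starting material
2 | N-ethyl-N-nitrosourea | CCN(N=O)C(N)=O | starting material
3 | diazoethane | CC=[N+]=[N-] | intermediate
4 | (2R,8aS)-2,8a-dimethyl-3,4,8,8a-tetrahydronaphthalene-1,6(2H,7H)-dione | C[C@]12CCC(=O)C=C1CC[C@@H](C)C2=O | intermediate
5 | (4aS,5S,6R)-5-hydroxy-4a,6-dimethyl-4,4a,5,6,7,8-hexahydronaphthalen-2(3H)-one | C[C@]12CCC(=O)C=C1CC[C@@H](C)[C@@H]2O | intermediate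
6 | (4aS,5S,6R)-5-hydroxy-1,1,4a,6-tetramethyl-3,4,4a,5,6,7-hexahydronaphthalen-2(1H)-one | C[C@]12CCC(=O)C(C)(C)C1=CC[C@@H](C)[C@@H]2O | intermediate
7 | (1S,2R,8aS)-2,5,5,8a-tetramethyl-1,2,3,5,6,7,8,8a-octahydronaphthalen-1-ol | C[C@]12CCCC(C)(C)C1=CC[C@@H](C)[C@@H]2O | intermediate
8 | (1S,2R,4aS,8aS)-2,5,5,8a-tetramethyldecahydronaphthalen-1-ol | C[C@]12CCCC(C)(C)[C@@H]1CC[C@@H](C)[C@@H]2O | intermediate
9 | (2R,4aS,8aS)-2,5,5,8a-tetramethyloctahydronaphthalen-1(2H)-one | C[C@]12CCCC(C)(C)[C@@H]1CC[C@@H](C)C2=O | intermediate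
10 | (4aS,8aS)-2,5,5,8a-tetramethyl-3,4,4a,5,6,7,8,8a-octahydronaphthalen-1-yl trifluoromethanesulfonate | C[C@]12CCCC(C)(C)[C@@H]1CCC(C)=C2OS(=O)(=O)C(F)(F)F | intermediate
11 | (4aS,8aS)-1-ethenyl-2,5,5,8a-tetramethyl-3,4,4a,5,6,7,8,8a-octahydronaphthalene | C[C@]12CCCC(C)(C)[C@@H]1CCC(C)=C2C=C | intermediate
12 | furan-3-carbaldehyde | O=Cc1ccoc1 | starting material
13 | (R)-1-(furan-3-yl)but-3-en-1-ol | C=CC[C@@H](O)c1ccoc1 | intermediate
14 | (R)-1-(furan-3-yl)but-3-en-1-yl prop-2-enoate | C=CC[C@@H](OC(=O)C=C)c1ccoc1 | intermediate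
15 | (R)-6-(furan-3-yl)-5,6-dihydro-2H-pyran-2-one | O=C1C=CC[C@H](c2ccoc2)O1 | intermediate
16 | (R)-6-(furan-3-yl)-3-iodo-5,6-dihydro-2H-pyran-2-one | O=C1C(I)=CC[C@H](c2ccoc2)O1 | intermediate
17 | 9-{2-[(4aS,8aS)-2,5,5,8a-tetramethyl-3,4,4a,5,6,7,8,8a-octahydronaphthalen-1-yl]ethyl}-9-borabicyclo[3.3.1]nonane | C[C@]12CCCC(C)(C)[C@@H]1CCC(C)=C2CCB1C2CCCC1CCC2 | intermediate
18 | (6R)-6-(furan-3-yl)-3-{2-[(4aS,8aS)-2,5,5,8a-tetramethyl-3,4,4a,5,6,7,8,8a-octahydronaphthalen-1-yl]ethyl}-5,6-dihydro-2H-pyran-2-one | C[C@]12CCCC(C)(C)[C@@H]1CCC(C)=C2CCC1=CC[C@H](c2ccoc2)OC1=O | intermediate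
19 | (1R,3Z)-1-(furan-3-yl)-4-(hydroxymethyl)-6-[(4aS,8aS)-2,5,5,8a-tetramethyl-3,4,4a,5,6,7,8,8a-octahydronaphthalen-1-yl]hex-3-en-1-ol | C[C@]12CCCC(C)(C)[C@@H]1CCC(C)=C2CC/C(=C/C[C@@H](O)c1ccoc1)CO | intermediate
20 | 5-hydroxy-4-{(1R,3Z)-1-hydroxy-4-(hydroxymethyl)-6-[(4aS,8aS)-2,5,5,8a-tetramethyl-3,4,4a,5,6,7,8,8a-octahydronaphthalen-1-yl]hex-3-en-1-yl}furan-2(5H)-one (both C5 epimers) | C[C@]12CCCC(C)(C)[C@@H]1CCC(C)=C2CC/C(=C/C[C@@H](O)C1=CC(=O)OC1O)CO | intermediate
21 | 4-{(1R,3Z)-1-hydroxy-4-(hydroxymethyl)-6-[(4aS,8aS)-2,5,5,8a-tetramethyl-3,4,4a,5,6,7,8,8a-octahydronaphthalen-1-yl]hex-3-en-1-yl}furan-2(5H)-one | CC1=C(CC/C(=C/C[C@@H](O)C2=CC(=O)OC2)CO)[C@@]2(C)CCCC(C)(C)[C@@H]2CC1 | target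

**Totals and risks**

Total step count: 15. Longest linear sequence: 11 steps (steps 1–8, 13, 14, 15).

Steps most likely to fail:

Step 1. The reactive, non-stabilised diazoalkane may give competing migration of the quaternary carbon, epoxide formation or repeated insertion, and the catalyst may be held by the enone oxygen so that conversion stalls. Fallback: setting out from 1, insertion of ethyl diazoacetate (BF3·OEt2, CH2Cl2, 0 °C) is slower, more selective for migration of the less substituted carbon, and self-limiting because the product is enolised. It should give the ring-enlarged β-keto ester ethyl (8aS)-8a-methyl-1,6-dioxo-1,2,3,4,6,7,8,8a-octahydronaphthalene-2-carboxylate F1. C-methylation at the doubly activated carbon (K2CO3, MeI, acetone) should then give ethyl (8aS)-2,8a-dimethyl-1,6-dioxo-1,2,3,4,6,7,8,8a-octahydronaphthalene-2-carboxylate F2. Krapcho dealkoxycarbonylation (LiCl, wet DMSO, 150 °C) comes back to the route at 4.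

Step 12. The enoate may be too poor an acceptor for the pyridine-triggered addition–iodination–elimination, and the furan ring may be iodinated or degraded in competition. Fallback: the halogen is brought in with the acyl group and the lactone is closed after the coupling. Setting out from 13, esterification with 2-bromoacrylic acid (DCC, DMAP, CH2Cl2, 0 °C) should give (R)-1-(furan-3-yl)but-3-en-1-yl 2-bromoprop-2-enoate F3. B-alkyl Suzuki–Miyaura coupling of F3 with alkylborane 17 (PdCl2(dppf), Cs2CO3, DMF/H2O) should give (R)-1-(furan-3-yl)but-3-en-1-yl 2-methylidene-4-[(4aS,8aS)-2,5,5,8a-tetramethyl-3,4,4a,5,6,7,8,8a-octahydronaphthalen-1-yl]butanoate F4. Ring-closing metathesis (Grubbs II, toluene, 80 °C) comes back to the route at 18.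

Step 15. Singlet oxygen may undergo ene reactions with the C8=C9 and C13=C14 double bonds in competition with capture by the furan, and the hydroxybutenolide may be over-reduced. Fallback: the furan is oxidised without singlet oxygen. Setting out from 19, iridium-catalysed C–H borylation ([Ir(OMe)(cod)]2, dtbpy, B2pin2 and HBpin, THF, rt) should occur at the furan α-position remote from the side chain. The two hydroxyls are O-borylated in situ and released on work-up. This should give (2Z,5R)-5-[5-(4,4,5,5-tetramethyl-1,3,2-dioxaborolan-2-yl)furan-3-yl]-2-{2-[(4aS,8aS)-2,5,5,8a-tetramethyl-3,4,4a,5,6,7,8,8a-octahydronaphthalen-1-yl]ethyl}pent-2-ene-1,5-diol F5. Oxidation of the furyl boronate (NaBO3·4H2O, THF/H2O) and tautomerisation of the resulting 2-hydroxyfuran into conjugation (Et3N) comes back to the route at 21.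

**Further compounds**

F1 | step 1 | ethyl (8aS)-8a-methyl-1,6-dioxo-1,2,3,4,6,7,8,8a-octahydronaphthalene-2-carboxylate | C[C@]12CCC(=O)C=C1CCC(C(=O)OCC)C2=O
F2 | step 1 | ethyl (8aS)-2,8a-dimethyl-1,6-dioxo-1,2,3,4,6,7,8,8a-octahydronaphthalene-2-carboxylate | C[C@]12CCC(=O)C=C1CCC(C)(C(=O)OCC)C2=O
F3 | step 12 | (R)-1-(furan-3-yl)but-3-en-1-yl 2-bromoprop-2-enoate | C=CC[C@@H](OC(=O)C(Br)=C)c1ccoc1
F4 | step 12 | (R)-1-(furan-3-yl)but-3-en-1-yl 2-methylidene-4-[(4aS,8aS)-2,5,5,8a-tetramethyl-3,4,4a,5,6,7,8,8a-octahydronaphthalen-1-yl]butanoate | C[C@]12CCCC(C)(C)[C@@H]1CCC(C)=C2CCC(=C)C(=O)O[C@H](CC=C)c1ccoc1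
F5 | step 15 | (2Z,5R)-5-[5-(4,4,5,5-tetramethyl-1,3,2-dioxaborolan-2-yl)furan-3-yl]-2-{2-[(4aS,8aS)-2,5,5,8a-tetramethyl-3,4,4a,5,6,7,8,8a-octahydronaphthalen-1-yl]ethyl}pent-2-ene-1,5-diol | C[C@]12CCCC(C)(C)[C@@H]1CCC(C)=C2CC/C(=C/C[C@@H](O)c1coc(B2OC(C)(C)C(C)(C)O2)c1)CO
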